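**Plan**

- Retrosynthesis: rings A and B are opened together at C5–C10 and C1–C2 (retro-Diels–Alder through the C3 enol ether). Then C4–C18 (methylation), C4=C5 (Knoevenagel), C1=C10 (methylenation), C6–C7 (aldol), C13–C16 (ketyl–alkyne, ring D), C8–C15 (conjugate propargylation), C6–C8 and C9–C10 (vinylogous ester chemistry) are cut.
- Forward: ring C is a commercial cyclohexenone; ring D closes in step 6; rings A and B close together in step 13. Ring B (C5, C6, C8, C9, C10) is the last ring of the skeleton and no ring forms after it; steps 14–18 only adjust C4, C3, C7 and C20.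
- Feature used: C10 is quaternary and carries the C20 formyl group, so C10=C1 is a 2-substituted acrolein. The C2=C3(O)–C4(CO2R)=C5 edge of ring A is a 2-siloxydiene. C6–C8–C9 of the bicyclo[3.2.1]octane is a three-atom tether, so the new C5–C10 bond closes the five-membered ring B while the cyclohexene ring A forms.
- Stereochemistry: C9 by catalytic asymmetric allylation; C8 anti to the C9 substituent; C13 by the bridge; C6 by the enolate face; C5 and C10 in the cycloaddition; C4 by methylation anti to C20; C3 by equatorial hydride attack.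

Key step: step 13

Remark: gibberellane numbering (C1–C20) is used for all intermediates, α being the face of C19 and C20 and β the face of H-5, H-9 and C7; the target is treated in its open 19-acid/20-aldehyde form, which can equilibrate with the 19,20-lactol.

**Route**

Step 1
Reactants: 1 3-ethoxycyclohex-2-en-1-one; 2 prop-2-en-1-yl carbonochloridate (allyl chloroformate)
Product: 3 5-ethoxycyclohexa-1,5-dien-1-yl prop-2-en-1-yl carbonate
Conditions: LiN(iPr)2, TMEDA, THF, −78 °C; then 2, −78 °C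
Reagents that add atoms: none
Why: Kinetic deprotonation of the vinylogous ester at the α' carbon (the future C9) and O-acylation of the lithium enolate by the chloroformate (enol carbonate formation) should give the substrate for decarboxylative allylation.

Step 2
Reactants: 3 5-ethoxycyclohexa-1,5-dien-1-yl prop-2-en-1-yl carbonate
Product: 4 (6S)-3-ethoxy-6-(prop-2-en-1-yl)cyclohex-2-en-1-one
Conditions: Pd2(dba)3·CHCl3 (2.5 mol %), trans-N,N'-(cyclohexane-1,2-diyl)bis[2-(diphenylphosphanyl)benzamide] (6 mol %), 1,4-dioxane, 23 °C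
Reagents that add atoms: none
Why: Palladium-catalysed decarboxylative asymmetric allylic alkylation (Tsuji–Trost type) releases CO2 and recombines the enolate with the π-allyl fragment inside the chiral ligand pocket, which should set the tertiary C9 centre as 6S (the ligand enantiomer is the one that gives this sense).

Step 3
Reactants: 4 (6S)-3-ethoxy-6-(prop-2-en-1-yl)cyclohex-2-en-1-one; 5 methyl acetate
Product: 7 methyl 2-[(6S)-3-oxo-6-(prop-2-en-1-yl)cyclohex-1-en-1-yl]acetate, via carbinol adduct 6 (not isolated)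
Conditions: 5, LiN(iPr)2, THF, −78 °C; then 4, −78 to −40 °C; then 1 M aq. HCl, 0 °C
Reagents that add atoms: water, O
Why: Stork–Danheiser transposition: 1,2-addition of the lithium ester enolate to the vinylogous ester carbonyl, then acid hydrolysis of the enol ether and dehydration, should give the transposed enone with C6/C5 on C8 while C9 is not involved.

Step 4
Reactants: 7 methyl 2-[(6S)-3-oxo-6-(prop-2-en-1-yl)cyclohex-1-en-1-yl]acetate; 8 tributyl(propa-1,2-dien-1-yl)stannane
Product: 9 methyl 2-[(1R,2S)-5-oxo-2-(prop-2-en-1-yl)-1-(prop-2-yn-1-yl)cyclohexyl]acetate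
Conditions: TiCl4, CH2Cl2, −78 °C
Reagents that add atoms: none
Why: Lewis-acid-promoted conjugate propargylation (Sakurai-type SE2' addition of the allenylstannane to the TiCl4-activated enone) should create the quaternary C8 with the new C15 group anti to the C9 allyl substituent, as usual for 4-substituted cyclohexenones.

Step 5
Reactants: 9 methyl 2-[(1R,2S)-5-oxo-2-(prop-2-en-1-yl)-1-(prop-2-yn-1-yl)cyclohexyl]acetate
Product: 11 methyl 2-[(1R,2S)-2-(2,2-dimethoxyethyl)-5-oxo-1-(prop-2-yn-1-yl)cyclohexyl]acetate, via keto aldehyde 10 (not isolated)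
Conditions: OsO4 (2 mol %), NaIO4, 2,6-lutidine, dioxane–H2O, 23 °C; then HC(OMe)3, CeCl3·7H2O (cat.), MeOH, 23 °C
Reagents that add atoms: sodium periodate, [Na+].[O-]I(=O)(=O)=O (oxygen of aldehyde 10); trimethyl orthoformate, COC(OC)OC (methoxy groups of 11)
Why: Lemieux–Johnson cleavage is selective for the monosubstituted alkene over the alkyne and gives the C20 aldehyde, which CeCl3-catalysed acetalisation should protect chemoselectively in the presence of the ring ketone.

Step 6
Reactants: 11 methyl 2-[(1R,2S)-2-(2,2-dimethoxyethyl)-5-oxo-1-(prop-2-yn-1-yl)cyclohexyl]acetate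
Product: 12 methyl 2-[(1R,2S,5S)-2-(2,2-dimethoxyethyl)-5-hydroxy-6-methylidenebicyclo[3.2.1]octan-1-yl]acetate
Conditions: SmI2 (2.5 equiv), HMPA, tBuOH, THF, 0 °C
Reagents that add atoms: none
Why: Reductive ketyl–alkyne cyclisation (5-exo-dig addition of the ketyl at C13 to the alkyne, then reduction and protonation of the vinyl radical) should close ring D and give the bridgehead C13 alcohol and the exocyclic C16 methylene, the C13 configuration being fixed by the bridged geometry.

Step 7
Reactants: 12 methyl 2-[(1R,2S,5S)-2-(2,2-dimethoxyethyl)-5-hydroxy-6-methylidenebicyclo[3.2.1]octan-1-yl]acetate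
Product: 14 methyl (2S)-3-[(tert-butyldimethylsilyl)oxy]-2-[(1S,2S,5S)-2-(2,2-dimethoxyethyl)-5-hydroxy-6-methylidenebicyclo[3.2.1]octan-1-yl]propanoate, via hydroxy ester 13 (not isolated)
Conditions: LiN(iPr)2 (2.3 equiv), THF, −78 °C; HCHO (gas), −78 °C; then TBSCl, imidazole, DMF, 0 °C
Reagents that add atoms: formaldehyde, C=O; tert-butyldimethylsilyl chloride, CC(C)(C)[Si](C)(C)Cl
Why: Aldol addition of the lithium ester enolate to formaldehyde should set C6, the electrophile approaching the A1,3-minimised enolate rotamer on the face away from the C15–C16 bridge, and TBSCl then silylates only the primary alkoxide.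

Step 8
Reactants: 14 methyl (2S)-3-[(tert-butyldimethylsilyl)oxy]-2-[(1S,2S,5S)-2-(2,2-dimethoxyethyl)-5-hydroxy-6-methylidenebicyclo[3.2.1]octan-1-yl]propanoate
Product: 15 (2S)-3-[(tert-butyldimethylsilyl)oxy]-2-[(1S,2S,5S)-2-(2,2-dimethoxyethyl)-5-hydroxy-6-methylidenebicyclo[3.2.1]octan-1-yl]propanal
Conditions: iBu2AlH (2.2 equiv), CH2Cl2, −78 °C; aq. KNaC4H4O6 work-up
Reagents that add atoms: none
Why: Partial reduction of the methyl ester by iBu2AlH should stop at the aldehyde because the tetrahedral aluminate, chelated by the β-silyloxy group, is stable at −78 °C.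

Step 9
Reactants: 15 (2S)-3-[(tert-butyldimethylsilyl)oxy]-2-[(1S,2S,5S)-2-(2,2-dimethoxyethyl)-5-hydroxy-6-methylidenebicyclo[3.2.1]octan-1-yl]propanal; 16 prop-2-en-1-yl 3-oxobutanoate (allyl acetoacetate)
Product: 17 prop-2-en-1-yl (2Z,4S)-2-acetyl-5-[(tert-butyldimethylsilyl)oxy]-4-[(1S,2S,5S)-2-(2,2-dimethoxyethyl)-5-hydroxy-6-methylidenebicyclo[3.2.1]octan-1-yl]pent-2-enoate
Conditions: piperidine (10 mol %), AcOH (10 mol %), 4 Å MS, CH2Cl2, 0 to 23 °C
Reagents that add atoms: none
Why: Knoevenagel condensation of the aldehyde with the β-keto ester should give the alkylidene acetoacetate, whose favoured Z isomer has the ester cis to C6 and the coplanar acetyl group trans to it.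

Step 10
Reactants: 17 prop-2-en-1-yl (2Z,4S)-2-acetyl-5-[(tert-butyldimethylsilyl)oxy]-4-[(1S,2S,5S)-2-(2,2-dimethoxyethyl)-5-hydroxy-6-methylidenebicyclo[3.2.1]octan-1-yl]pent-2-enoate
Product: 18 prop-2-en-1-yl (2Z,4S)-2-acetyl-5-[(tert-butyldimethylsilyl)oxy]-4-[(1S,2S,5S)-5-hydroxy-6-methylidene-2-(2-oxoethyl)bicyclo[3.2.1]octan-1-yl]pent-2-enoate
Conditions: PPTS (cat.), acetone–H2O, 45 °C
Reagents that add atoms: water, O
Why: Mild acid-catalysed acetal hydrolysis should release the C20 aldehyde and leave the primary TBS ether, the tertiary allylic alcohol and the alkylidene acetoacetate intact.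

Step 11
Reactants: 18 prop-2-en-1-yl (2Z,4S)-2-acetyl-5-[(tert-butyldimethylsilyl)oxy]-4-[(1S,2S,5S)-5-hydroxy-6-methylidene-2-(2-oxoethyl)bicyclo[3.2.1]octan-1-yl]pent-2-enoate
Product: 19 prop-2-en-1-yl (2Z,4S)-2-acetyl-5-[(tert-butyldimethylsilyl)oxy]-4-[(1S,2R,5S)-5-hydroxy-6-methylidene-2-(3-oxoprop-1-en-2-yl)bicyclo[3.2.1]octan-1-yl]pent-2-enoate
Conditions: [CH2=NMe2]I (3 equiv), Et3N, CH2Cl2, 23 °C
Reagents that add atoms: N,N-dimethylmethyleneiminium iodide, C[N+](C)=C.[I-]
Why: Eschenmoser methylenation (Mannich reaction of the aldehyde enol with the iminium salt, then elimination of dimethylamine) should turn the CH2CHO arm into the 2-substituted acrolein, the iminium ion being far more electrophilic than the internal alkylidene acetoacetate.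

Step 12
Reactants: 19 prop-2-en-1-yl (2Z,4S)-2-acetyl-5-[(tert-butyldimethylsilyl)oxy]-4-[(1S,2R,5S)-5-hydroxy-6-methylidene-2-(3-oxoprop-1-en-2-yl)bicyclo[3.2.1]octan-1-yl]pent-2-enoate
Product: 20 prop-2-en-1-yl (2Z,4S)-5-[(tert-butyldimethylsilyl)oxy]-4-[(1S,2R,5S)-6-methylidene-2-(3-oxoprop-1-en-2-yl)-5-[(triethylsilyl)oxy]bicyclo[3.2.1]octan-1-yl]-2-{1-[(triethylsilyl)oxy]ethenyl}pent-2-enoate
Conditions: Et3SiOTf (2.5 equiv), Et3N, CH2Cl2, −78 to 0 °C
Reagents that add atoms: triethylsilyl trifluoromethanesulfonate, CC[Si](CC)(CC)OS(=O)(=O)C(F)(F)F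
Why: Soft enolisation of the methyl ketone (O-silylation, then kinetic deprotonation of the methyl group and not of the hindered C6–H) should give the cross-conjugated 2-siloxydiene, and the tertiary C13 alcohol is silylated in the same operation.

Step 13
Reactants: 20 prop-2-en-1-yl (2Z,4S)-5-[(tert-butyldimethylsilyl)oxy]-4-[(1S,2R,5S)-6-methylidene-2-(3-oxoprop-1-en-2-yl)-5-[(triethylsilyl)oxy]bicyclo[3.2.1]octan-1-yl]-2-{1-[(triethylsilyl)oxy]ethenyl}pent-2-enoate
Product: 21 prop-2-en-1-yl 7-[(tert-butyldimethylsilyl)oxy]-20-oxo-3,13-bis[(triethylsilyl)oxy]-18-norgibberella-3,16-dien-19-oate (5β-H, 6α-H, 9β-H, 10α-formyl)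
Conditions: PhMe (0.005 M), BHT (cat.), 110 °C
Reagents that add atoms: none
Why: Thermal intramolecular Diels–Alder reaction: the 2-siloxydiene C2=C3–C4=C5 (largest HOMO coefficient at C2) and the 2-substituted acrolein C1=C10 (largest LUMO coefficient at C1) should combine in a concerted, asynchronous [4+2] cycloaddition that forms C1–C2 and C5–C10 and leaves the silyl enol ether of the C3 ketone with the C19 ester on C4. The closest known reaction type is the intramolecular Diels–Alder reaction of nona-1,3,8-trienes activated by an acyl group on C8, which gives angularly functionalised trans-hydrindanes. Ring A is closed as the new cyclohexene of the cycloaddition (C1, C2, C3, C4, C5, C10), and ring B as the five-membered ring made of the C6–C8–C9 tether and the new C5–C10 bond (fused mode, the tether joining the diene terminus to the substituted dienophile carbon). C10 is controlled by C9: in the reactive rotamer H-9 eclipses the C10=C1 bond (allylic strain), so the diene, which can only arrive from the C8 side, puts C1 on the face of H-9 and leaves C20 α; C5 is controlled by the endo position of the formyl group with the tether exo, which is the trans-fused mode and gives H-5 β, and by C6, whose hydrogen eclipses the Z alkene (A1,3 strain against the cis ester) so that the face syn to C8 reacts. The step needs trans ring fusion, one π-face of each component and an accessible s-cis diene; the rigid bicyclo[3.2.1]octane tether, the matched C6 and C9 centres, the endo preference of the aldehyde and the Z geometry that keeps C6 outside the diene are expected to secure them. High dilution and a radical inhibitor should suppress intermolecular cycloaddition and polymerisation of the enal.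

Step 14
Reactants: 21 prop-2-en-1-yl 7-[(tert-butyldimethylsilyl)oxy]-20-oxo-3,13-bis[(triethylsilyl)oxy]-18-norgibberella-3,16-dien-19-oate
Product: 22 prop-2-en-1-yl 7-[(tert-butyldimethylsilyl)oxy]-3,20-dioxo-13-[(triethylsilyl)oxy]gibberell-16-en-19-oate (4β-methyl, 4α-ester)
Conditions: Bu4NF (1.05 equiv), MeI (10 equiv), THF, −78 to 0 °C
Reagents that add atoms: iodomethane, CI
Why: Fluoride cleaves the silyl enol ether and the resulting β-keto ester enolate should undergo C-methylation on the face opposite to the axial C20 formyl group and to C6, which places C18 β and the C19 ester α (the sense known for methylation of 3-oxo-4-carboalkoxy decalins with an angular group).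

Step 15
Reactants: 22 prop-2-en-1-yl 7-[(tert-butyldimethylsilyl)oxy]-3,20-dioxo-13-[(triethylsilyl)oxy]gibberell-16-en-19-oate
Product: 23 prop-2-en-1-yl 7,13-dihydroxy-20,20-dimethoxy-3-oxogibberell-16-en-19-oate
Conditions: CSA (cat.), HC(OMe)3, MeOH, 23 °C
Reagents that add atoms: trimethyl orthoformate, COC(OC)OC
Why: Acid-catalysed acetalisation should mask the neopentyl C20 aldehyde while methanolysis under the same conditions removes the primary TBS and the tertiary TES ethers, the hindered α-quaternary C3 ketone not forming a ketal.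

Step 16
Reactants: 23 prop-2-en-1-yl 7,13-dihydroxy-20,20-dimethoxy-3-oxogibberell-16-en-19-oate
Product: 25 13-hydroxy-20,20-dimethoxy-3-oxogibberell-16-ene-7,19-dioic acid 19-(prop-2-en-1-yl) ester, via C7 aldehyde 24 (not isolated)
Conditions: TEMPO (20 mol %), PhI(OAc)2 (2.5 equiv), MeCN–pH 7 phosphate buffer, 23 °C
Reagents that add atoms: water, O
Why: TEMPO/PhI(OAc)2 oxidation should convert the primary C7 alcohol through the aldehyde and its hydrate into the carboxylic acid, without touching the tertiary alcohol or the alkene, and leave C6 in its thermodynamically preferred configuration (carboxyl trans to C4).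

Step 17
Reactants: 25 13-hydroxy-20,20-dimethoxy-3-oxogibberell-16-ene-7,19-dioic acid 19-(prop-2-en-1-yl) ester
Product: 26 3β,13-dihydroxy-20,20-dimethoxygibberell-16-ene-7,19-dioic acid 19-(prop-2-en-1-yl) ester
Conditions: LiBH(sBu)3 (3.5 equiv), THF, −78 °C; aq. NH4Cl
Reagents that add atoms: none
Why: The bulky trialkylborohydride should attack the α-quaternary cyclohexanone along the equatorial trajectory and give the axial 3β-alcohol, cis to the C18 methyl group.

Step 18
Reactants: 26 3β,13-dihydroxy-20,20-dimethoxygibberell-16-ene-7,19-dioic acid 19-(prop-2-en-1-yl) ester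
Product: 28 3β,13-dihydroxy-20-oxogibberell-16-ene-7,19-dioic acid (target), via diacid acetal 27 (not isolated)
Conditions: Pd(PPh3)4 (5 mol %), morpholine, THF, 23 °C; then AcOH–H2O (3:1), 40 °C
Reagents that add atoms: water, O
Why: Tsuji–Trost deallylation cleaves the hindered C19 ester by ionisation at the allyl group, and mild aqueous acid should then hydrolyse the dimethyl acetal (assisted by the neighbouring C19 acid) to the C20 aldehyde without protonating the 16-ene.

**Compound list**

1 | 3-ethoxycyclohex-2-en-1-one | CCOC1=CC(=O)CCC1 | starting material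
2 | prop-2-en-1-yl carbonochloridate (allyl chloroformate) | C=CCOC(Cl)=O | starting material
3 | 5-ethoxycyclohexa-1,5-dien-1-yl prop-2-en-1-yl carbonate | CCOC1=CC(OC(=O)OCC=C)=CCC1 | intermediate
4 | (6S)-3-ethoxy-6-(prop-2-en-1-yl)cyclohex-2-en-1-one | CCOC1=CC(=O)[C@H](CC=C)CC1 | intermediate
5 | methyl acetate | COC(C)=O | starting material
6 | methyl 2-[(6S)-3-ethoxy-1-hydroxy-6-(prop-2-en-1-yl)cyclohex-2-en-1-yl]acetate (carbinol adduct, present as lithium alkoxide, both C1 epimers) | CCOC1=CC(O)(CC(=O)OC)[C@H](CC=C)CC1 | intermediate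
7 | methyl 2-[(6S)-3-oxo-6-(prop-2-en-1-yl)cyclohex-1-en-1-yl]acetate | COC(=O)CC1=CC(=O)CC[C@H]1CC=C | intermediate
8 | tributyl(propa-1,2-dien-1-yl)stannane | C=C=C[Sn](CCCC)(CCCC)CCCC | starting material
9 | methyl 2-[(1R,2S)-5-oxo-2-(prop-2-en-1-yl)-1-(prop-2-yn-1-yl)cyclohexyl]acetate | COC(=O)C[C@@]1(CC#C)CC(=O)CC[C@H]1CC=C | intermediate
10 | methyl 2-[(1R,2S)-5-oxo-2-(2-oxoethyl)-1-(prop-2-yn-1-yl)cyclohexyl]acetate | COC(=O)C[C@@]1(CC#C)CC(=O)CC[C@H]1CC=O | intermediate
11 | methyl 2-[(1R,2S)-2-(2,2-dimethoxyethyl)-5-oxo-1-(prop-2-yn-1-yl)cyclohexyl]acetate | COC(=O)C[C@@]1(CC#C)CC(=O)CC[C@H]1CC(OC)OC | intermediate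
12 | methyl 2-[(1R,2S,5S)-2-(2,2-dimethoxyethyl)-5-hydroxy-6-methylidenebicyclo[3.2.1]octan-1-yl]acetate | C=C1C[C@]2(CC(=O)OC)C[C@@]1(O)CC[C@H]2CC(OC)OC | intermediate
13 | methyl (2S)-2-[(1S,2S,5S)-2-(2,2-dimethoxyethyl)-5-hydroxy-6-methylidenebicyclo[3.2.1]octan-1-yl]-3-hydroxypropanoate | C=C1C[C@]2([C@@H](CO)C(=O)OC)C[C@@]1(O)CC[C@H]2CC(OC)OC | intermediate
14 | methyl (2S)-3-[(tert-butyldimethylsilyl)oxy]-2-[(1S,2S,5S)-2-(2,2-dimethoxyethyl)-5-hydroxy-6-methylidenebicyclo[3.2.1]octan-1-yl]propanoate | C=C1C[C@]2([C@@H](CO[Si](C)(C)C(C)(C)C)C(=O)OC)C[C@@]1(O)CC[C@H]2CC(OC)OC | intermediate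
15 | (2S)-3-[(tert-butyldimethylsilyl)oxy]-2-[(1S,2S,5S)-2-(2,2-dimethoxyethyl)-5-hydroxy-6-methylidenebicyclo[3.2.1]octan-1-yl]propanal | C=C1C[C@]2([C@@H](CO[Si](C)(C)C(C)(C)C)C=O)C[C@@]1(O)CC[C@H]2CC(OC)OC | intermediate
16 | prop-2-en-1-yl 3-oxobutanoate (allyl acetoacetate) | C=CCOC(=O)CC(C)=O | starting material
17 | prop-2-en-1-yl (2Z,4S)-2-acetyl-5-[(tert-butyldimethylsilyl)oxy]-4-[(1S,2S,5S)-2-(2,2-dimethoxyethyl)-5-hydroxy-6-methylidenebicyclo[3.2.1]octan-1-yl]pent-2-enoate | C=C1C[C@]2([C@@H](CO[Si](C)(C)C(C)(C)C)/C=C(/C(C)=O)C(=O)OCC=C)C[C@@]1(O)CC[C@H]2CC(OC)OC | intermediate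
18 | prop-2-en-1-yl (2Z,4S)-2-acetyl-5-[(tert-butyldimethylsilyl)oxy]-4-[(1S,2S,5S)-5-hydroxy-6-methylidene-2-(2-oxoethyl)bicyclo[3.2.1]octan-1-yl]pent-2-enoate | C=C1C[C@]2([C@@H](CO[Si](C)(C)C(C)(C)C)/C=C(/C(C)=O)C(=O)OCC=C)C[C@@]1(O)CC[C@H]2CC=O | intermediate
19 | prop-2-en-1-yl (2Z,4S)-2-acetyl-5-[(tert-butyldimethylsilyl)oxy]-4-[(1S,2R,5S)-5-hydroxy-6-methylidene-2-(3-oxoprop-1-en-2-yl)bicyclo[3.2.1]octan-1-yl]pent-2-enoate | C=C1C[C@]2([C@@H](CO[Si](C)(C)C(C)(C)C)/C=C(/C(C)=O)C(=O)OCC=C)C[C@@]1(O)CC[C@H]2C(=C)C=O | intermediate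
20 | prop-2-en-1-yl (2Z,4S)-5-[(tert-butyldimethylsilyl)oxy]-4-[(1S,2R,5S)-6-methylidene-2-(3-oxoprop-1-en-2-yl)-5-[(triethylsilyl)oxy]bicyclo[3.2.1]octan-1-yl]-2-{1-[(triethylsilyl)oxy]ethenyl}pent-2-enoate | C=C1C[C@]2([C@@H](CO[Si](C)(C)C(C)(C)C)/C=C(/C(=C)O[Si](CC)(CC)CC)C(=O)OCC=C)C[C@@]1(O[Si](CC)(CC)CC)CC[C@H]2C(=C)C=O | intermediate
21 | prop-2-en-1-yl 7-[(tert-butyldimethylsilyl)oxy]-20-oxo-3,13-bis[(triethylsilyl)oxy]-18-norgibberella-3,16-dien-19-oate (5β-H, 6α-H, 9β-H, 10α-formyl) | C=C1C[C@]23C[C@@]1(O[Si](CC)(CC)CC)CC[C@H]2[C@]1(C=O)CCC(O[Si](CC)(CC)CC)=C(C(=O)OCC=C)[C@H]1[C@@H]3CO[Si](C)(C)C(C)(C)C | intermediate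
22 | prop-2-en-1-yl 7-[(tert-butyldimethylsilyl)oxy]-3,20-dioxo-13-[(triethylsilyl)oxy]gibberell-16-en-19-oate (4β-methyl, 4α-ester) | C=C1C[C@]23C[C@@]1(O[Si](CC)(CC)CC)CC[C@H]2[C@]1(C=O)CCC(=O)[C@@](C)(C(=O)OCC=C)[C@H]1[C@@H]3CO[Si](C)(C)C(C)(C)C | intermediate
23 | prop-2-en-1-yl 7,13-dihydroxy-20,20-dimethoxy-3-oxogibberell-16-en-19-oate | C=C1C[C@]23C[C@@]1(O)CC[C@H]2[C@]1(C(OC)OC)CCC(=O)[C@@](C)(C(=O)OCC=C)[C@H]1[C@@H]3CO | intermediate
24 | prop-2-en-1-yl 13-hydroxy-20,20-dimethoxy-3,7-dioxogibberell-16-en-19-oate (C7 aldehyde) | C=C1C[C@]23C[C@@]1(O)CC[C@H]2[C@]1(C(OC)OC)CCC(=O)[C@@](C)(C(=O)OCC=C)[C@H]1[C@@H]3C=O | intermediate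
25 | 13-hydroxy-20,20-dimethoxy-3-oxogibberell-16-ene-7,19-dioic acid 19-(prop-2-en-1-yl) ester | C=C1C[C@]23C[C@@]1(O)CC[C@H]2[C@]1(C(OC)OC)CCC(=O)[C@@](C)(C(=O)OCC=C)[C@H]1[C@@H]3C(=O)O | intermediate
26 | 3β,13-dihydroxy-20,20-dimethoxygibberell-16-ene-7,19-dioic acid 19-(prop-2-en-1-yl) ester | C=C1C[C@]23C[C@@]1(O)CC[C@H]2[C@]1(C(OC)OC)CC[C@H](O)[C@@](C)(C(=O)OCC=C)[C@H]1[C@@H]3C(=O)O | intermediate
27 | 3β,13-dihydroxy-20,20-dimethoxygibberell-16-ene-7,19-dioic acid | C=C1C[C@]23C[C@@]1(O)CC[C@H]2[C@]1(C(OC)OC)CC[C@H](O)[C@@](C)(C(=O)O)[C@H]1[C@@H]3C(=O)O | intermediate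
28 | 3β,13-dihydroxy-20-oxogibberell-16-ene-7,19-dioic acid (CNP0236431.1) | C=C1C[C@]23C[C@@]1(O)CC[C@H]2[C@]1(C=O)CC[C@H](O)[C@@](C)(C(=O)O)[C@H]1[C@@H]3C(=O)O | target

**Totals and risks**

Total step count: 18. Longest linear sequence: 18 steps (compound 1 to compound 28).

Steps most likely to fail:

1. Step 13. Competition between the endo-formyl (trans-fused) and exo (cis-fused) transition states, attack on the wrong π-face, or loss of the silyl enol ether before cyclisation would erode the yield of the required adduct. Fallback: an amine-catalysed annulation that needs no silyl enol ether. It sets out from compound 19: pyrrolidine (20 mol %) and AcOH in CHCl3 at 23 °C convert the methyl ketone into a cross-conjugated 2-aminodiene, which should undergo the amine-catalysed [4+2] annulation with the tethered acrolein and, after hydrolysis, give the β-keto ester prop-2-en-1-yl 7-[(tert-butyldimethylsilyl)oxy]-13-hydroxy-3,20-dioxo-18-norgibberell-16-en-19-oate F1. C-methylation (K2CO3, MeI, acetone) should give prop-2-en-1-yl 7-[(tert-butyldimethylsilyl)oxy]-13-hydroxy-3,20-dioxogibberell-16-en-19-oate F2, which under the conditions of step 15 comes back to the route at compound 23.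

2. Step 7. Poor facial selectivity of the aldol addition would give the C6 epimer, which is mismatched in the cycloaddition. Fallback: catalyst control in place of substrate control. It sets out from compound 12: iBu2AlH (CH2Cl2, −78 °C) should reduce the ester to 2-[(1R,2S,5S)-2-(2,2-dimethoxyethyl)-5-hydroxy-6-methylidenebicyclo[3.2.1]octan-1-yl]acetaldehyde F3. Enamine-catalysed α-hydroxymethylation (aqueous formaldehyde, 2-[diphenyl(trimethylsilyloxy)methyl]pyrrolidine in the enantiomeric form that gives 2S, pH 7 buffer, toluene) should give (2S)-2-[(1S,2S,5S)-2-(2,2-dimethoxyethyl)-5-hydroxy-6-methylidenebicyclo[3.2.1]octan-1-yl]-3-hydroxypropanal F4. Silylation (TBSCl, imidazole, DMF) comes back to the route at compound 15.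

3. Step 9. Slow condensation of the hindered α-branched aldehyde, epimerisation at C6 through the enamine, and formation of the E isomer are the likely problems. Fallback: Horner–Wadsworth–Emmons olefination in place of amine-catalysed condensation. It sets out from compound 15: prop-2-en-1-yl 2-(diethoxyphosphoryl)-3-oxobutanoate with NaH in THF (0 to 40 °C) gives a weakly basic, doubly stabilised phosphonate anion that should deliver compound 17 directly, where it comes back to the route; no new compound is made.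

**Further compounds**

F1 | step 13 | prop-2-en-1-yl 7-[(tert-butyldimethylsilyl)oxy]-13-hydroxy-3,20-dioxo-18-norgibberell-16-en-19-oate (C4 epimers or enol) | C=C1C[C@]23C[C@@]1(O)CC[C@H]2[C@]1(C=O)CCC(=O)C(C(=O)OCC=C)[C@H]1[C@@H]3CO[Si](C)(C)C(C)(C)C
F2 | step 13 | prop-2-en-1-yl 7-[(tert-butyldimethylsilyl)oxy]-13-hydroxy-3,20-dioxogibberell-16-en-19-oate | C=C1C[C@]23C[C@@]1(O)CC[C@H]2[C@]1(C=O)CCC(=O)[C@@](C)(C(=O)OCC=C)[C@H]1[C@@H]3CO[Si](C)(C)C(C)(C)C
F3 | step 7 | 2-[(1R,2S,5S)-2-(2,2-dimethoxyethyl)-5-hydroxy-6-methylidenebicyclo[3.2.1]octan-1-yl]acetaldehyde | C=C1C[C@]2(CC=O)C[C@@]1(O)CC[C@H]2CC(OC)OC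
F4 | step 7 | (2S)-2-[(1S,2S,5S)-2-(2,2-dimethoxyethyl)-5-hydroxy-6-methylidenebicyclo[3.2.1]octan-1-yl]-3-hydroxypropanal | C=C1C[C@]2([C@@H](CO)C=O)C[C@@]1(O)CC[C@H]2CC(OC)OC
F0 | step 9 | none | none
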